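The target is epicatechin-(4β→6)-epicatechin-(4β→6)-epicatechin. Everything rests on cutting C4–C4a in the pyran (C ring) of the terminal unit. Its A ring then becomes a 3,5-dihydroxyphenyl ether with a local twofold axis through O1–C8a and C6. C4a and C8 are therefore equivalent, so ring closure can only deliver the elusive 4→6 pattern. The precursor is the bromine-capped, benzylated upper dimer, made from (−)-epicatechin. It bears a phloroglucinol ring at C4, whose unhindered para oxygen carries a chiral aryl(oxiranyl)methyl group. One 6-endo epoxide–arene closure forms the last ring, unveils the 3-OH and translates the threo ether into the 2,3-cis geometry.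

Key step: step 11

Remark: the SMILES is read as three (2R,3R) units with both interflavan bonds 3,4-trans (4β). Flavan numbering (O1, C2–C4, C4a, C5–C8, C8a, B ring primed) is used for the upper, middle and terminal unit. Compounds 1, 8, 10 and 11 are taken as commercial.

Step 1
Reactants: 1 (−)-epicatechin
Product: 2 3,5,7,3',4'-penta-O-benzyl-(−)-epicatechin (2R,3R)
Conditions: NaH, BnBr, DMF, −10 °C to rt
Reagents that add atoms: benzyl bromide, BrCc1ccccc1
Why: Williamson ether synthesis on all five hydroxyl groups (four phenoxides first, then the C3 alkoxide), with C2 and C3 untouched because rapid capping of the 4'-phenoxide at low temperature shuts off the ring-opening path to C2 epimerisation.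

Step 2
Reactants: 2 penta-O-benzylepicatechin
Product: 3 4β-(2-ethoxyethoxy)-3,5,7,3',4'-penta-O-benzylepicatechin (2,3-cis, 3,4-trans)
Conditions: DDQ, 2-ethoxyethanol, CH2Cl2, rt
Reagents that add atoms: 2-ethoxyethanol, CCOCCO
Why: Benzylic C–H oxidation by hydride abstraction with DDQ gives the C4 cation stabilised by the 5,7-dioxygenated A ring, and the alcohol adds anti to the pseudo-axial 3-OBn, which sets C4 as 4β (3,4-trans).

Step 3
Reactants: 3 4β-(2-ethoxyethoxy)-penta-O-benzylepicatechin
Product: 4 8-bromo-4β-(2-ethoxyethoxy)-3,5,7,3',4'-penta-O-benzylepicatechin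
Conditions: NBS (1.0 equiv), CH2Cl2, −78 to 0 °C
Reagents that add atoms: N-bromosuccinimide, O=C1CCC(=O)N1Br
Why: Electrophilic aromatic bromination (SEAr) takes C8, flanked by O1 and 7-OBn and the most nucleophilic A-ring carbon, ahead of the more crowded C6, so that C6 stays as the only nucleophilic site.

Step 4
Reactants: 4 8-bromo-4β-(2-ethoxyethoxy)-penta-O-benzylepicatechin
Product: 5 8-bromo-4β-[(2,6-dimethylphenyl)sulfanyl]-3,5,7,3',4'-penta-O-benzylepicatechin
Conditions: 2,6-dimethylbenzenethiol (3 equiv), BF3·OEt2, CH2Cl2, −78 °C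
Reagents that add atoms: 2,6-dimethylbenzenethiol, Cc1cccc(C)c1S
Why: Lewis acid promoted SN1 exchange of the C4 ether for a thiol through the same C4 cation, again with attack anti to 3-OBn (4β), gives a hindered aryl thioether that hard Lewis acids leave alone at low temperature (latent leaving group).

Step 5
Reactants: 3 4β-(2-ethoxyethoxy)-penta-O-benzylepicatechin
Product: 6 6,8-dibromo-4β-(2-ethoxyethoxy)-3,5,7,3',4'-penta-O-benzylepicatechin
Conditions: NBS (2.2 equiv), CH2Cl2, −40 °C to rt
Reagents that add atoms: N-bromosuccinimide, O=C1CCC(=O)N1Br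
Why: Twofold SEAr bromination fills both nucleophilic A-ring carbons (C6 and C8), so this unit can act only as an electrophile and cannot condense with itself.

Step 6
Reactants: 6 6,8-dibromo-4β-(2-ethoxyethoxy)-penta-O-benzylepicatechin; 5 8-bromo-4β-arylsulfanyl-penta-O-benzylepicatechin
Product: 7 [6,8-dibromo-penta-O-benzylepicatechin]-(4β→6)-[8-bromo-4β-(2,6-dimethylphenylsulfanyl)-penta-O-benzylepicatechin]
Conditions: BF3·OEt2, 4 Å MS, CH2Cl2, −78 to −40 °C
Reagents that add atoms: none
Why: Friedel–Crafts type flavan-4-yl cation/arene coupling with orthogonal leaving groups, in which BF3 ionises only the chelating oxygen leaving group of 6, the sole free A-ring carbon of 5 (C6) captures the cation, and approach anti to 3-OBn sets the upper C4 as 4β (3,4-trans).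

Step 7
Reactants: 7 tribromo dimer thioether; 8 phloroglucinol (anhydrous, large excess)
Product: 9 [6,8-dibromo-penta-O-benzylepicatechin]-(4β→6)-[8-bromo-penta-O-benzylepicatechin]-(4β→2)-phloroglucinol
Conditions: AgBF4, THF, 0 °C, dark
Reagents that add atoms: none
Why: Thiophilic activation of the C4 thioether by Ag(I) releases the middle-unit C4 cation under near-neutral conditions, and C3-symmetric phloroglucinol (three equivalent carbons) captures it in a Friedel–Crafts reaction anti to 3-OBn, which sets the middle C4 as 4β.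

Step 8
Reactants: 10 3,4-bis(benzyloxy)benzaldehyde; 11 vinylmagnesium bromide
Product: 12 rac-1-[3,4-bis(benzyloxy)phenyl]prop-2-en-1-ol
Conditions: THF, −78 to 0 °C; then aq NH4Cl
Reagents that add atoms: none
Why: Grignard 1,2-addition to the aldehyde gives the racemic allylic alcohol that carries C2, C3 and C4 of the terminal unit.

Step 9
Reactants: 12 rac-1-[3,4-bis(benzyloxy)phenyl]prop-2-en-1-ol
Product: 13 (S)-[3,4-bis(benzyloxy)phenyl][(R)-oxiran-2-yl]methanol (erythro)
Conditions: Ti(OiPr)4 (cat.), L-(+)-DIPT (cat.), t-BuOOH (0.45 equiv), 4 Å MS, CH2Cl2, −20 °C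
Reagents that add atoms: tert-butyl hydroperoxide, CC(C)(C)OO
Why: Sharpless kinetic resolution, in which with L-(+)-DIPT the (R)-alcohol is epoxidised much faster than the (S)-alcohol and on the face dictated by the tartrate, should give the erythro epoxy alcohol with the carbinol carbon S and the oxirane carbon R (future C3), the slow enantiomer being removed by chromatography.

Step 10
Reactants: 9 dimer–phloroglucinol adduct; 13 erythro epoxy alcohol
Product: 14 ether of 9 at the phloroglucinol oxygen para to the interflavan bond, carrying the (R)-[3,4-bis(benzyloxy)phenyl][(R)-oxiran-2-yl]methyl group (threo)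
Conditions: PPh3, DIAD, toluene–THF, −20 to 0 °C
Reagents that add atoms: none
Why: Mitsunobu etherification with SN2 inversion turns the S carbinol into the R aryl ether (future C2, erythro to threo), the electron-withdrawing oxirane and the cold non-polar medium holding back ionisation, and the bulky secondary oxyphosphonium salt should pick the para hydroxyl (two CH neighbours) over the two ortho hydroxyls buried beside the flavan-4-yl group.

Step 11
Reactants: 14 threo aryl (oxiranyl)methyl ether
Product: 15 [6,8-dibromo-penta-O-benzylepicatechin]-(4β→6)-[8-bromo-penta-O-benzylepicatechin]-(4β→6)-[3',4'-di-O-benzylepicatechin]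
Conditions: (CF3)2CHOH–CH2Cl2 (4:1), high dilution, 2,6-di-tert-butylpyridine (cat.), 40 °C
Reagents that add atoms: none
Why: HFIP hydrogen-bonds to the oxirane oxygen, the phloroglucinol-type ring of 14 (free OH groups ortho and para to the attacking carbon) attacks the terminal oxirane carbon in an intramolecular SEAr, and rearomatisation of the Wheland intermediate delivers the C4–C4a bond and the free 3-OH. The closest known reaction type is the intramolecular Friedel–Crafts epoxide–arene cycloalkylation of aryl glycidyl ethers to chroman-3-ols, known with Au(III), Fe(III) and fluorinated-alcohol activation. The pyran closes in the 6-endo-tet mode, since the 5-exo alternative would need backside attack at the more substituted oxirane carbon through a strained transition state and is not typical of this reaction class. No stereocentre is made or broken: C3 keeps its C–O bond (R) and C2 (R, set in step 10) is a spectator, so the threo ether maps onto the 2,3-cis epicatechin ring. Regiochemistry needs no control, because the two ring carbons ortho to the ether oxygen are exchanged by rotation about the O1–C8a···C6 axis and either closure gives the same 4→6-linked constitution, while the phenolic oxygens are meta to the tether and cannot reach the oxirane. The absence of any acid stronger than HFIP should spare the acid-labile interflavan bonds and the benzylic C2–O1 ether.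

Step 12
Reactants: 15 protected tribromo trimer
Product: 16 epicatechin-(4β→6)-epicatechin-(4β→6)-epicatechin (target)
Conditions: H2 (1 atm), Pd(OH)2/C, Et3N (3.3 equiv), THF–MeOH–H2O, rt
Reagents that add atoms: none
Why: Catalytic hydrogenolysis cleaves the twelve benzyl ethers and hydrodehalogenates the three aryl bromides in one operation, triethylamine taking up HBr so that the acid-labile interflavan bonds and all eight stereocentres stay intact.

Compound list

1 | (−)-epicatechin (2R,3R) | Oc1cc(O)c2c(c1)O[C@H](c1ccc(O)c(O)c1)[C@H](O)C2 | starting material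
2 | 3,5,7,3',4'-penta-O-benzyl-(−)-epicatechin | c1ccccc1COc1cc(OCc2ccccc2)c2c(c1)O[C@H](c1ccc(OCc3ccccc3)c(OCc3ccccc3)c1)[C@H](OCc1ccccc1)C2 | intermediate
3 | 4β-(2-ethoxyethoxy)-penta-O-benzylepicatechin | c1ccccc1COc1cc(OCc2ccccc2)c2c(c1)O[C@H](c1ccc(OCc3ccccc3)c(OCc3ccccc3)c1)[C@H](OCc1ccccc1)[C@H]2OCCOCC | intermediate
4 | 8-bromo-4β-(2-ethoxyethoxy)-penta-O-benzylepicatechin | c1ccccc1COc1cc(OCc2ccccc2)c2c(c1Br)O[C@H](c1ccc(OCc3ccccc3)c(OCc3ccccc3)c1)[C@H](OCc1ccccc1)[C@H]2OCCOCC | intermediate
5 | 8-bromo-4β-[(2,6-dimethylphenyl)sulfanyl]-penta-O-benzylepicatechin | c1ccccc1COc1cc(OCc2ccccc2)c2c(c1Br)O[C@H](c1ccc(OCc3ccccc3)c(OCc3ccccc3)c1)[C@H](OCc1ccccc1)[C@H]2Sc1c(C)cccc1C | intermediate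
6 | 6,8-dibromo-4β-(2-ethoxyethoxy)-penta-O-benzylepicatechin | c1ccccc1COc1c(Br)c(OCc2ccccc2)c2c(c1Br)O[C@H](c1ccc(OCc3ccccc3)c(OCc3ccccc3)c1)[C@H](OCc1ccccc1)[C@H]2OCCOCC | intermediate
7 | (4β→6) dimer, upper unit 6,8-dibromo, lower unit 8-bromo-4β-arylsulfanyl, deca-O-benzyl | c1ccccc1COc1c(Br)c(OCc2ccccc2)c2c(c1Br)O[C@H](c1ccc(OCc3ccccc3)c(OCc3ccccc3)c1)[C@H](OCc1ccccc1)[C@H]2c1c(OCc3ccccc3)c(Br)c2c(c1OCc3ccccc3)[C@H](Sc1c(C)cccc1C)[C@@H](OCc1ccccc1)[C@@H](c1ccc(OCc3ccccc3)c(OCc3ccccc3)c1)O2 | intermediate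
8 | phloroglucinol | Oc1cc(O)cc(O)c1 | starting material
9 | (4β→6) dimer-(4β→2)-phloroglucinol adduct | c1ccccc1COc1c(Br)c(OCc2ccccc2)c2c(c1Br)O[C@H](c1ccc(OCc3ccccc3)c(OCc3ccccc3)c1)[C@H](OCc1ccccc1)[C@H]2c1c(OCc3ccccc3)c(Br)c2c(c1OCc3ccccc3)[C@H](c1c(O)cc(O)cc1O)[C@@H](OCc1ccccc1)[C@@H](c1ccc(OCc3ccccc3)c(OCc3ccccc3)c1)O2 | intermediate
10 | 3,4-bis(benzyloxy)benzaldehyde | O=Cc1ccc(OCc2ccccc2)c(OCc2ccccc2)c1 | starting material
11 | vinylmagnesium bromide | C=C[Mg]Br | starting material
12 | rac-1-[3,4-bis(benzyloxy)phenyl]prop-2-en-1-ol | C=CC(O)c1ccc(OCc2ccccc2)c(OCc2ccccc2)c1 | intermediate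
13 | (S)-[3,4-bis(benzyloxy)phenyl][(R)-oxiran-2-yl]methanol | O[C@@H](c1ccc(OCc2ccccc2)c(OCc2ccccc2)c1)[C@H]1CO1 | intermediate
14 | para-O-{(R)-[3,4-bis(benzyloxy)phenyl][(R)-oxiran-2-yl]methyl} ether of 9 | c1ccccc1COc1c(Br)c(OCc2ccccc2)c2c(c1Br)O[C@H](c1ccc(OCc3ccccc3)c(OCc3ccccc3)c1)[C@H](OCc1ccccc1)[C@H]2c1c(OCc3ccccc3)c(Br)c2c(c1OCc3ccccc3)[C@H](c1c(O)cc(O[C@H](c3ccc(OCc4ccccc4)c(OCc4ccccc4)c3)[C@H]3CO3)cc1O)[C@@H](OCc1ccccc1)[C@@H](c1ccc(OCc3ccccc3)c(OCc3ccccc3)c1)O2 | intermediate
15 | dodeca-O-benzyl tribromo (4β→6),(4β→6) trimer with free terminal 3-, 5- and 7-OH | c1ccccc1COc1c(Br)c(OCc2ccccc2)c2c(c1Br)O[C@H](c1ccc(OCc3ccccc3)c(OCc3ccccc3)c1)[C@H](OCc1ccccc1)[C@H]2c1c(OCc3ccccc3)c(Br)c2c(c1OCc3ccccc3)[C@H](c1c(O)cc3c(c1O)C[C@@H](O)[C@@H](c1ccc(OCc4ccccc4)c(OCc4ccccc4)c1)O3)[C@@H](OCc1ccccc1)[C@@H](c1ccc(OCc3ccccc3)c(OCc3ccccc3)c1)O2 | intermediate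
16 | epicatechin-(4β→6)-epicatechin-(4β→6)-epicatechin | Oc1cc(O)c2c(c1)O[C@H](c1ccc(O)c(O)c1)[C@H](O)[C@H]2c1c(O)cc2c(c1O)[C@H](c1c(O)cc3c(c1O)C[C@@H](O)[C@@H](c1ccc(O)c(O)c1)O3)[C@@H](O)[C@@H](c1ccc(O)c(O)c1)O2 | target

Total step count: 12. Longest linear sequence: 9 steps (1, 2, 3, 4, 6, 7, 10, 11, 12).

Steps most likely to fail

Step 10. The three phenolic oxygens may be discriminated poorly, and the oxyphosphonium salt of the electron-rich benzylic alcohol may partly ionise, which would erode the inversion. The fallback sets out from 8 and 13 and comes back at 14. It moves the site decision from the O-alkylation to the C–C coupling.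
- A Mitsunobu reaction of 13 with an excess of 8, whose three hydroxyl groups are equivalent, gives the mono-ether 5-{(R)-[3,4-bis(benzyloxy)phenyl][(R)-oxiran-2-yl]methoxy}benzene-1,3-diol F1 without any site question.
- This mono-ether then takes the place of 8 in the silver-promoted coupling with 7 (AgBF4, 2,6-di-tert-butyl-4-methylpyridine, THF, −20 °C). The hindered base takes up the acid so that the oxirane survives.
- The cation should attack the ring carbon between the two free hydroxyl groups, para to the bulky ether, which gives 14.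

Step 6. Capture of the C4 cation by the crowded, bromine-deactivated C6 may be slow. That would leave time for transfer of the arylsulfanyl group from 5 to the cation (scrambling of leaving groups) or for proton loss to a flav-3-ene. The fallback sets out from 6 and comes back at 9. It inverts the order of the orthogonal activations.
- Thiol exchange on 6 (2,6-dimethylbenzenethiol, BF3·OEt2, −78 °C) gives 6,8-dibromo-4β-[(2,6-dimethylphenyl)sulfanyl]-penta-O-benzylepicatechin F2.
- Soft activation (AgOTf, 2,6-di-tert-butyl-4-methylpyridine, CH2Cl2, −40 °C) removes the thiolate irreversibly as its silver salt. Compound 4, whose ether oxygen is a poor nucleophile, serves as the C6 nucleophile and gives the (4β→6) dimer with a lower-unit 4β-(2-ethoxyethoxy) group F3.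
- Hard activation of this dimer (BF3·OEt2, THF–CH2Cl2, −20 °C) in the presence of excess 8 gives 9.

Step 11. The benzylic C2–O1 ether may ionise, or the lower interflavan bond may suffer acidolysis in the strongly ionising medium, before the ring closes. The fallback sets out from 14 and comes back at 16. It moves the closure from a free phloroglucinol nucleus under solvent activation to a fully etherified nucleus under metal catalysis.
- Benzylation of the two phenols (BnBr, K2CO3, acetone) gives the bis(benzyl ether) of 14 F4. Its interflavan bond no longer has a phenol-assisted cleavage path.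
- Catalytic AuCl3/AgOTf in 1,2-dichloroethane at rt effects the same 6-endo epoxide–arene cycloalkylation in a non-ionising solvent. The product is the tetradeca-O-benzyl tribromo trimer with free terminal 3-OH F5.
- Hydrogenolysis under the conditions of step 12 gives 16.

Further compounds

F1 | step 10 | 5-{(R)-[3,4-bis(benzyloxy)phenyl][(R)-oxiran-2-yl]methoxy}benzene-1,3-diol | Oc1cc(O)cc(O[C@H](c2ccc(OCc3ccccc3)c(OCc3ccccc3)c2)[C@H]2CO2)c1
F2 | step 6 | 6,8-dibromo-4β-[(2,6-dimethylphenyl)sulfanyl]-penta-O-benzylepicatechin | c1ccccc1COc1c(Br)c(OCc2ccccc2)c2c(c1Br)O[C@H](c1ccc(OCc3ccccc3)c(OCc3ccccc3)c1)[C@H](OCc1ccccc1)[C@H]2Sc1c(C)cccc1C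
F3 | step 6 | (4β→6) dimer with a lower-unit 4β-(2-ethoxyethoxy) group | c1ccccc1COc1c(Br)c(OCc2ccccc2)c2c(c1Br)O[C@H](c1ccc(OCc3ccccc3)c(OCc3ccccc3)c1)[C@H](OCc1ccccc1)[C@H]2c1c(OCc3ccccc3)c(Br)c2c(c1OCc3ccccc3)[C@H](OCCOCC)[C@@H](OCc1ccccc1)[C@@H](c1ccc(OCc3ccccc3)c(OCc3ccccc3)c1)O2
F4 | step 11 | bis(benzyl ether) of 14 | c1ccccc1COc1c(Br)c(OCc2ccccc2)c2c(c1Br)O[C@H](c1ccc(OCc3ccccc3)c(OCc3ccccc3)c1)[C@H](OCc1ccccc1)[C@H]2c1c(OCc3ccccc3)c(Br)c2c(c1OCc3ccccc3)[C@H](c1c(OCc4ccccc4)cc(O[C@H](c3ccc(OCc4ccccc4)c(OCc4ccccc4)c3)[C@H]3CO3)cc1OCc4ccccc4)[C@@H](OCc1ccccc1)[C@@H](c1ccc(OCc3ccccc3)c(OCc3ccccc3)c1)O2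
F5 | step 11 | tetradeca-O-benzyl tribromo trimer with free terminal 3-OH | c1ccccc1COc1c(Br)c(OCc2ccccc2)c2c(c1Br)O[C@H](c1ccc(OCc3ccccc3)c(OCc3ccccc3)c1)[C@H](OCc1ccccc1)[C@H]2c1c(OCc3ccccc3)c(Br)c2c(c1OCc3ccccc3)[C@H](c1c(OCc4ccccc4)cc3c(c1OCc4ccccc4)C[C@@H](O)[C@@H](c1ccc(OCc4ccccc4)c(OCc4ccccc4)c1)O3)[C@@H](OCc1ccccc1)[C@@H](c1ccc(OCc3ccccc3)c(OCc3ccccc3)c1)O2
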